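- Late in the ash flask, the flask asked about, the left-handed product stood near 18.1% of the charge, the mean of the last 4 readings, though the last of them, 19.4%, sat above the others.

the same everywhere: left-handed substrate 0.48 M; right-handed substrate 0.48 M; reagent 0.288 M

|  | free catalyst | remark | time |
|---|---|---|---|
| ash | 13 mM | the very flask that is asked about, followed so far |  |
| maple | 26 mM | run made earlier |  |
| flask | 13 mM |  | 30 h |

| ash: time / h | ash: left-handed product / % | maple: time / min | maple: left-handed product / % |
|---|---|---|---|
| 1.50 | 10.6 | 6.00 | 5.0 |
| 5.00 | 16.8 | 12.0 | 6.3 |
| 8.00 | 17.2 | 20.0 | 8.9 |
| 12.0 | 17.7 | 25.0 | 9.7 |
| 20.0 | 18.1 | 30.0 | 9.7 |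
| 25.0 | 19.4 | 40.0 | 11.3 |

(standard deviation of a reading: 0.5 percentage points)

- free catalyst is single-handed; left-handed substrate and right-handed substrate are mirror images of each other, charged as a racemate, each of them at the stated concentration
- left-handed product taken out counts as made
- the analysis behind the earlier runs scatters by 0.5 percentage points, standard deviation
- steps under discussion: free catalyst -> spent catalyst B; reagent + free catalyst + right-handed substrate -> free catalyst + right-handed product; reagent + free catalyst + left-handed substrate -> free catalyst + left-handed product; free catalyst -> spent catalyst A; reagent <-> dormant form
- additions bring no volume worth counting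

- Friday's: at 30 h take out 90% of the left-handed product then present, then wait 2.5 d
- Monday's: at 30 h add free catalyst, 100% of the amount charged, then wait 2.5 d
- Sunday's: at 30 h add reagent, 100% of the amount charged, then wait 2.5 d
- Tuesday's: change nothing and wait 2.5 d more

* left-handed product, in percent of the left-handed substrate and right-handed substrate together first charged, at 30 h
* which option adds most left-handed product ("none" when 2 percentage points or less is all one gets) (Friday's / Monday's / Sunday's / Tuesday's / none)
* left-handed product present, with what was taken out counted in, in percent of the left-handed substrate and right-handed substrate together first charged, after Friday's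
* left-handed product present, with what was taken out counted in, in percent of the left-handed substrate and right-handed substrate together first charged, after Sunday's

- I built the flask up by steps, first with the main step and nothing else: one reagent per product, with reagent at 30.0% of the charge and left-handed substrate at 50.0%, so reagent is the limiting reagent. That end state lies at 30.0%, and ash stopped lower, so this step could not be the whole story.
- Next I let free catalyst die. By 5.00 h ash held 16.8%, nearly all of its stop, so I took the stop to be the end of the catalyst's working life. I took the rate to go with live catalyst times the remaining shares of reagent and left-handed substrate, and integrating gave 2.38 for ash. I called this the reach of a dose: the working life a dose of catalyst supplies, proportional to the dose while the catalyst's rate of dying stays the same, equal to ln[b(r − p)/(r(b − p))] divided by (r − b), with b and r the charged shares of reagent and left-handed substrate and p the stop.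
- Then came the dormant form. Maple made 5.0% in 6.00 min but 6.3 percentage points in the next 34.0 min, which I read as reagent going dormant within minutes. Once the two have balanced, a two-way step scales the rate by a constant, so I let it sit inside the reach.
- I committed to about 18.1% now, and to no gain from waiting, taking product out or adding reagent. Monday's doubles the reach and gives 24.0%, a gain of 5.9 points.
- The forecast gave 19.4% now, 23.5% after Friday's and 32% after Sunday's, and chose Sunday's, holding that “Fresh reagent should give a new burst”. There we parted.
- The flask gave 18.3% now, 18.3% after Friday's and 18.4% after Sunday's, and Monday's was best, adding 5.5 points.

    free catalyst → spent catalyst B (k = 0.00515 min⁻¹)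
    reagent + free catalyst + right-handed substrate → free catalyst + right-handed product (k = 0.0213 M⁻² min⁻¹)
    reagent + free catalyst + left-handed substrate → free catalyst + left-handed product (k = 2.97 M⁻² min⁻¹)
    free catalyst → spent catalyst A (k = 6.08 × 10⁻⁶ min⁻¹)
    reagent ⇌ dormant form (K = 2.03, k = 0.0984 min⁻¹)

In this flask free catalyst had, at 1.11 h, a half-life of 2.2 h by its step to spent catalyst B, far shorter than the 30 h waited. At 30.0 h it stood at 0.00932% of its charge, with reagent at 12.6% of its own charge and dormant form at 25.7% of the reagent charge. Monday's second dose added 5.5 points where the doubled reach gave 5.9 points. For the neighbour flask with 0.49 M of reagent and the same charge of free catalyst, the same reach gives 27.6%, and that flask held 28.0%.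

(Readings and results were computed from invented constants; the scatter is artificial.)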